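## Retrosynthetic overview

1. The Z-enyne is attached last, by Z-selective enyne cross-metathesis on the vinyl group of the finished oxocene, then desilylation.
2. The oxocene (the only ring) is closed by a bromonium-induced 8-endo attack of the C7 hydroxyl on C13 of an acyclic dichloro-triene-diol; this one step makes the ring and sets C12 and C13.
3. The C5–C7 triad of that diol comes from an achiral 4-enal: organocatalytic α-aminoxylation sets C7, and (Z)-γ-chloroallylboration sets C5 and C6.
4. The 4-enal, with its chain-cis chloroalkene, comes from a three-component coupling of (E)-hept-4-en-1-yne, chloride and acrolein by anti-chloropalladation.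
5. The enyne comes from (E)-1-bromopent-2-ene and ethynylmagnesium bromide.

Assumption: target atoms are numbered C1 (alkyne CH) to C15 (ethyl CH3), with O7 the oxygen on C7 that becomes the ring oxygen; commercial (E)-1-bromopent-2-ene is taken as the pure E isomer.

## Route

Step 1
Reactants: 1 (E)-1-bromopent-2-ene; 2 ethynylmagnesium bromide
Product: 3 (E)-hept-4-en-1-yne
Conditions: HC≡CMgBr (3 equiv), CuBr·SMe2 (5 mol%), THF, 0 °C → rt
Reagents that add atoms: none
Why: Copper-catalysed SN2 coupling of an alkynyl Grignard reagent with a primary allylic bromide gives the skipped enyne with the E alkene retained, and the excess acetylide suppresses double allylation.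

Step 2
Reactants: 3 (E)-hept-4-en-1-yne; 4 acrolein
Product: 5 (4E,7E)-5-chlorodeca-4,7-dienal
Conditions: Pd(OAc)2 (5 mol%), LiCl (10 equiv), acrolein (3 equiv), AcOH, 25 °C
Reagents that add atoms: lithium chloride, [Li+].[Cl-]
Why: Three-component coupling catalysed by divalent palladium (anti-chloropalladation of the terminal alkyne, insertion of acrolein, protonolysis of the C–Pd bond): at high chloride concentration chloride adds to the internal alkyne carbon opposite to palladium, so Cl ends trans to the new CH2 and the C8–C9=C10–C11 chain is cis, as the ring needs.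

Step 3
Reactants: 5 (4E,7E)-5-chlorodeca-4,7-dienal; 6 allyl chloride
Product: 9 (3S,4S,5R,7E,10E)-3,8-dichloro-5-[(phenylamino)oxy]trideca-1,7,10-trien-4-ol, via α-aminoxy aldehyde 7 (not isolated), via chloroallylborane 8 (not isolated)
Conditions: (a) PhNO (0.95 equiv), L-proline (20 mol%), CH2Cl2, 0 °C; (b) solution filtered cold into 8 [6, Cy2NH/n-BuLi, (+)-Ipc2BOMe, Et2O–THF, −95 °C; then BF3·OEt2], −95 °C, 4 h; (c) HOCH2CH2NH2, rt
Reagents that add atoms: nitrosobenzene, O=Nc1ccccc1
Why: Proline-catalysed α-aminoxylation (enamine catalysis; L-proline gives the 2R aldehyde, which becomes C7) is followed by Oehlschlager–Brown (Z)-γ-chloroallylboration through a chair transition state, which gives the syn chlorohydrin and, with the borane from (+)-Ipc2BOMe, Re-face attack on the aldehyde (C6 S, C5 S) under reagent control.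

Step 4
Reactants: 9 (3S,4S,5R,7E,10E)-3,8-dichloro-5-[(phenylamino)oxy]trideca-1,7,10-trien-4-ol
Product: 10 (3S,4S,5R,7E,10E)-3,8-dichlorotrideca-1,7,10-triene-4,5-diol
Conditions: CuSO4·5H2O (30 mol%), MeOH, 0 °C → rt
Reagents that add atoms: none
Why: Copper-catalysed N–O bond cleavage of the O-alkyl N-phenylhydroxylamine frees O7 without touching the allylic chloride or any stereocentre.

Step 5
Reactants: 10 (3S,4S,5R,7E,10E)-3,8-dichlorotrideca-1,7,10-triene-4,5-diol
Product: 11 (1S,2S)-1-[(2R,4E,7S,8R)-7-bromo-5-chloro-8-ethyl-3,6,7,8-tetrahydro-2H-oxocin-2-yl]-2-chlorobut-3-en-1-ol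
Conditions: TBCO (1.1 equiv, slow addition), CH2Cl2 (2 mM), −40 → 0 °C
Reagents that add atoms: 2,4,4,6-tetrabromocyclohexa-2,5-dien-1-one (TBCO), O=C1C(Br)=CC(Br)(Br)C=C1Br
Why: Proposed new method: TBCO transfers Br+ reversibly to the most electron-rich alkene (the E C12=C13 bond; the chloroalkene and the vinyl group next to C5–Cl are deactivated), O7 opens the bromonium ion at C13 in the 8-endo mode because C12 carries the electron-poor 2-chloroallyl arm and the ring-cis chloroalkene holds O7 near C13, anti opening of the E alkene fixes Br and ethyl trans (12S,13R), and the cis-2,8 arrangement with both α-substituents pseudo-equatorial is the lower transition state; the closest known reaction type is the bromonium-induced cyclisation of laurediols to the same oxocene skeleton with lactoperoxidase or TBCO, which is known only in low yield.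

Step 6
Reactants: 12 ethynyltri(propan-2-yl)silane; 13 vinyl bromide
Product: 14 but-3-en-1-yn-1-yltri(propan-2-yl)silane
Conditions: Pd(PPh3)4 (2 mol%), CuI (4 mol%), iPr2NH, THF, 0 °C → rt
Reagents that add atoms: none
Why: Sonogashira coupling of a terminal alkyne with a vinyl bromide gives the silyl-capped enyne partner for the metathesis.

Step 7
Reactants: 11 (1S,2S)-1-[(2R,4E,7S,8R)-7-bromo-5-chloro-8-ethyl-3,6,7,8-tetrahydro-2H-oxocin-2-yl]-2-chlorobut-3-en-1-ol; 14 but-3-en-1-yn-1-yltri(propan-2-yl)silane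
Product: 15 (1S,2S,3Z)-1-[(2R,4E,7S,8R)-7-bromo-5-chloro-8-ethyl-3,6,7,8-tetrahydro-2H-oxocin-2-yl]-2-chloro-6-[tri(propan-2-yl)silyl]hex-3-en-5-yn-1-ol
Conditions: 14 (5 equiv), second-generation Grubbs catalyst RuCl2(=CHPh)(H2IMes)(PCy3) (10 mol%), CH2Cl2, 40 °C
Reagents that add atoms: none
Why: Z-selective enyne cross-metathesis: the ruthenium alkynylcarbene from 14 reacts only with the monosubstituted alkene of 11 (the ring chloroalkene is inert) and the slim alkynyl group favours the cis ruthenacyclobutane, giving the 3Z enyne.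

Step 8
Reactants: 15 (1S,2S,3Z)-1-[(2R,4E,7S,8R)-7-bromo-5-chloro-8-ethyl-3,6,7,8-tetrahydro-2H-oxocin-2-yl]-2-chloro-6-[tri(propan-2-yl)silyl]hex-3-en-5-yn-1-ol
Product: 16 (1S,2S,3Z)-1-[(2R,4E,7S,8R)-7-bromo-5-chloro-8-ethyl-3,6,7,8-tetrahydro-2H-oxocin-2-yl]-2-chlorohex-3-en-5-yn-1-ol
Conditions: Bu4NF/AcOH (1:1), THF, 0 °C → rt
Reagents that add atoms: none
Why: Fluoride-mediated protodesilylation of the alkynylsilane, buffered with AcOH so that the C6 alkoxide cannot close onto C5 to form an epoxide.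

## Compound list

1 | (E)-1-bromopent-2-ene | CC/C=C/CBr | starting material
2 | ethynylmagnesium bromide | C#C[Mg]Br | starting material
3 | (E)-hept-4-en-1-yne | C#CC/C=C/CC | intermediate
4 | acrolein | C=CC=O | starting material
5 | (4E,7E)-5-chlorodeca-4,7-dienal | O=CCC/C=C(/Cl)C/C=C/CC | intermediate
6 | allyl chloride | C=CCCl | starting material
7 | (2R,4E,7E)-5-chloro-2-[(phenylamino)oxy]deca-4,7-dienal | O=C[C@H](ONc1ccccc1)C/C=C(/Cl)C/C=C/CC | intermediate
8 | [(2Z)-3-chloroprop-2-en-1-yl]bis(isopinocampheyl)borane, Ipc groups of the (−)-α-pinene series | Cl/C=C\CB([C@H]1C[C@H]2C[C@@H]([C@@H]1C)C2(C)C)[C@H]1C[C@H]2C[C@@H]([C@@H]1C)C2(C)C | intermediate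
9 | (3S,4S,5R,7E,10E)-3,8-dichloro-5-[(phenylamino)oxy]trideca-1,7,10-trien-4-ol | C=C[C@H](Cl)[C@@H](O)[C@H](ONc1ccccc1)C/C=C(/Cl)C/C=C/CC | intermediate
10 | (3S,4S,5R,7E,10E)-3,8-dichlorotrideca-1,7,10-triene-4,5-diol | C=C[C@H](Cl)[C@@H](O)[C@H](O)C/C=C(/Cl)C/C=C/CC | intermediate
11 | (1S,2S)-1-[(2R,4E,7S,8R)-7-bromo-5-chloro-8-ethyl-3,6,7,8-tetrahydro-2H-oxocin-2-yl]-2-chlorobut-3-en-1-ol | C=C[C@H](Cl)[C@@H](O)[C@H]1C/C=C(/Cl)C[C@H](Br)[C@@H](CC)O1 | intermediate
12 | ethynyltri(propan-2-yl)silane | C#C[Si](C(C)C)(C(C)C)C(C)C | starting material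
13 | vinyl bromide | C=CBr | starting material
14 | but-3-en-1-yn-1-yltri(propan-2-yl)silane | C=CC#C[Si](C(C)C)(C(C)C)C(C)C | intermediate
15 | (1S,2S,3Z)-1-[(2R,4E,7S,8R)-7-bromo-5-chloro-8-ethyl-3,6,7,8-tetrahydro-2H-oxocin-2-yl]-2-chloro-6-[tri(propan-2-yl)silyl]hex-3-en-5-yn-1-ol | CC(C)[Si](C(C)C)(C(C)C)C#C/C=C\[C@H](Cl)[C@@H](O)[C@H]1C/C=C(/Cl)C[C@H](Br)[C@@H](CC)O1 | intermediate
16 | (1S,2S,3Z)-1-[(2R,4E,7S,8R)-7-bromo-5-chloro-8-ethyl-3,6,7,8-tetrahydro-2H-oxocin-2-yl]-2-chlorohex-3-en-5-yn-1-ol | C#C/C=C\[C@H](Cl)[C@@H](O)[C@H]1C/C=C(/Cl)C[C@H](Br)[C@@H](CC)O1 | target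

## Step count and risks

Total step count: 8. Longest linear sequence: 7 (steps 1, 2, 3, 4, 5, 7, 8).

**Step 5, the 8-endo ring closure.** This is the most likely step to fail. O7 can also attack C12 (7-exo), O6 can close onto C12, O7 can attack the vinyl group at C4 (5-exo), and bromide or phenoxide can capture the bromonium ion. A modest yield and a diastereomer separation are expected.

The fallback closes the ring one stage earlier, on a substrate in which O7 is the only nucleophile and no vinyl group is present. It sets out from 5. Aminoxylation as in step 3 followed by NaBH4 gives (2R,4E,7E)-5-chloro-2-[(phenylamino)oxy]deca-4,7-dien-1-ol F1. TBSCl and imidazole give N-{[(2R,4E,7E)-1-{[tert-butyl(dimethyl)silyl]oxy}-5-chlorodeca-4,7-dien-2-yl]oxy}aniline F2. CuSO4·5H2O in MeOH gives (2R,4E,7E)-1-{[tert-butyl(dimethyl)silyl]oxy}-5-chlorodeca-4,7-dien-2-ol F3. TBCO under the step 5 conditions gives tert-butyl{[(2R,4E,7S,8R)-7-bromo-5-chloro-8-ethyl-3,6,7,8-tetrahydro-2H-oxocin-2-yl]methoxy}dimethylsilane F4. Bu4NF gives [(2R,4E,7S,8R)-7-bromo-5-chloro-8-ethyl-3,6,7,8-tetrahydro-2H-oxocin-2-yl]methanol F5, and Dess–Martin periodinane gives (2R,4E,7S,8R)-7-bromo-5-chloro-8-ethyl-3,6,7,8-tetrahydro-2H-oxocine-2-carbaldehyde F6. Chloroallylboration of F6 with 8 comes back to the route at 11.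

**Step 3, aminoxylation and chloroallylboration in one flask.** Aldehyde 7 is labile and is used without isolation. The required 6,7-syn relationship runs against the intrinsic facial preference of an α-oxygenated aldehyde toward Z-γ-substituted allylboranes, so the diastereomer ratio rests on reagent control alone.

The fallback replaces reagent control by chelation control. It sets out from 7 (made from 5 as in step 3). MgBr2·OEt2 and tributyl[(2E)-3-chloroprop-2-en-1-yl]stannane F7 (from (E)-1,3-dichloropropene and Bu3SnLi) are added at −78 °C in CH2Cl2. The magnesium chelate between the aldehyde oxygen and the aminoxy oxygen directs attack to give the 6,7-syn product, and the open transition state of the allylstannane gives the 5,6-syn chlorohydrin. This comes back to the route at 9.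

**Step 2, the chloropalladation coupling.** The sense of chloropalladation depends on chloride concentration: syn addition would give the chain-trans chloroalkene, which cannot cyclise. Chloride is also a weaker nucleophile than bromide in this coupling, and the skipped enyne may isomerise.

The fallback builds the chloroalkene by directed hydroboration instead. It sets out from 1. Coupling with propargyl alcohol (CuI, K2CO3, NaI, DMF) gives (5E)-oct-5-en-2-yn-1-ol F8. Copper-catalysed formal hydroboration (CuCl, PCy3, NaOtBu, B2pin2, MeOH) adds H and boron syn with boron on the alkyne carbon distal to the hydroxyl, giving (2Z,5E)-3-(4,4,5,5-tetramethyl-1,3,2-dioxaborolan-2-yl)octa-2,5-dien-1-ol F9. CuCl2 in MeOH/H2O replaces boron by chlorine with retention to give (2E,5E)-3-chloroocta-2,5-dien-1-ol F10. CBr4/PPh3 gives (2E,5E)-1-bromo-3-chloroocta-2,5-diene F11. Alkylation of N-cyclohexylethanimine lithiated with LiN(iPr)2 gives (4E,7E)-5-chloro-N-cyclohexyldeca-4,7-dien-1-imine F12, and aqueous oxalic acid hydrolyses it, coming back to the route at 5.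

Further compounds

F1 | step 5 | (2R,4E,7E)-5-chloro-2-[(phenylamino)oxy]deca-4,7-dien-1-ol | OC[C@H](ONc1ccccc1)C/C=C(/Cl)C/C=C/CC
F2 | step 5 | N-{[(2R,4E,7E)-1-{[tert-butyl(dimethyl)silyl]oxy}-5-chlorodeca-4,7-dien-2-yl]oxy}aniline | CC(C)(C)[Si](C)(C)OC[C@H](ONc1ccccc1)C/C=C(/Cl)C/C=C/CC
F3 | step 5 | (2R,4E,7E)-1-{[tert-butyl(dimethyl)silyl]oxy}-5-chlorodeca-4,7-dien-2-ol | CC(C)(C)[Si](C)(C)OC[C@H](O)C/C=C(/Cl)C/C=C/CC
F4 | step 5 | tert-butyl{[(2R,4E,7S,8R)-7-bromo-5-chloro-8-ethyl-3,6,7,8-tetrahydro-2H-oxocin-2-yl]methoxy}dimethylsilane | CC(C)(C)[Si](C)(C)OC[C@H]1C/C=C(/Cl)C[C@H](Br)[C@@H](CC)O1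
F5 | step 5 | [(2R,4E,7S,8R)-7-bromo-5-chloro-8-ethyl-3,6,7,8-tetrahydro-2H-oxocin-2-yl]methanol | OC[C@H]1C/C=C(/Cl)C[C@H](Br)[C@@H](CC)O1
F6 | step 5 | (2R,4E,7S,8R)-7-bromo-5-chloro-8-ethyl-3,6,7,8-tetrahydro-2H-oxocine-2-carbaldehyde | O=C[C@H]1C/C=C(/Cl)C[C@H](Br)[C@@H](CC)O1
F7 | step 3 | tributyl[(2E)-3-chloroprop-2-en-1-yl]stannane | CCCC[Sn](CCCC)(CCCC)C/C=C/Cl
F8 | step 2 | (5E)-oct-5-en-2-yn-1-ol | OCC#CC/C=C/CC
F9 | step 2 | (2Z,5E)-3-(4,4,5,5-tetramethyl-1,3,2-dioxaborolan-2-yl)octa-2,5-dien-1-ol | OC/C=C(/B1OC(C)(C)C(C)(C)O1)C/C=C/CC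
F10 | step 2 | (2E,5E)-3-chloroocta-2,5-dien-1-ol | OC/C=C(/Cl)C/C=C/CC
F11 | step 2 | (2E,5E)-1-bromo-3-chloroocta-2,5-diene | BrC/C=C(/Cl)C/C=C/CC
F12 | step 2 | (4E,7E)-5-chloro-N-cyclohexyldeca-4,7-dien-1-imine | C1CCCCC1N=CCC/C=C(/Cl)C/C=C/CC
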